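**Retrosynthetic overview**
1. The dihydronaphthalene ring is formed last, by ring expansion: target ⇐ spiro[4.5]decatrienone, through a dienone–phenol 1,2-shift of the aryl-bearing carbon from the spiro carbon to the neighbouring ring carbon (5 → 6).
2. Spirodienone ⇐ guaiacyl p-quinone methide ⇐ achiral bis-arylidene hydroxy-aldehyde (asymmetric protonation, then ipso C–C bond to the para carbon of the syringyl phenol; the spiro-cyclopentene is the first carbocycle formed).
3. Bis-arylidene hydroxy-aldehyde ⇐ syringaldehyde + vanillylidene lactol (aldol condensation); lactol ⇐ vanillin + methyl 4-oxobutanoate (aldol condensation, then DIBAL-H).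
4. Syringaldehyde ⇐ p-cresol (bromination/side-chain oxidation, Cu-mediated methoxylation); vanillin ⇐ catechol + glyoxylic acid (mono-O-methylation, hydroxyalkylation/oxidative decarboxylation).

The enantiomer of the acid catalyst that gives the (1S,2R) series is used in step 8; the first run shows which one that is.

**Step 1**
Reactants: 1 p-cresol (4-methylphenol)
Product: 4 3,5-dibromo-4-hydroxybenzaldehyde, via 2,6-dibromo-4-methylphenol 2 (not isolated), via 2,6-dibromo-4-(dibromomethyl)phenol 3 (not isolated)
Conditions: Br2 (2.05 equiv), 1,2-dichlorobenzene, 35 °C; Br2 (2.05 equiv), 155 °C; then H2O, 100 °C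
Reagents that add atoms: bromine BrBr; water O
Why: ortho,ortho ring bromination (SEAr), high-temperature side-chain dibromination of the hindered phenol and hydrolysis of the benzal bromide follow the technical p-cresol route to this aldehyde; no stereocenter.

**Step 2**
Reactants: 4 3,5-dibromo-4-hydroxybenzaldehyde
Product: 5 syringaldehyde (4-hydroxy-3,5-dimethoxybenzaldehyde)
Conditions: NaOMe (5 equiv), CuCl (10 mol%), DMF–MeOH, 115 °C; then aq. HCl
Reagents that add atoms: sodium methoxide C[O-].[Na+]
Why: Cu(I)-catalysed Ullmann-type methoxylation of both aryl bromides ortho to the phenoxide, as in the technical syringaldehyde process.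

**Step 3**
Reactants: 6 catechol
Product: 7 guaiacol (2-methoxyphenol)
Conditions: MeI (1.0 equiv), K2CO3 (1.0 equiv), acetone, 56 °C
Reagents that add atoms: iodomethane CI
Why: Williamson mono-O-methylation with one equivalent of MeI; veratrole and catechol are removed by base/acid extraction and distillation.

**Step 4**
Reactants: 7 guaiacol, 8 glyoxylic acid
Product: 11 vanillin (4-hydroxy-3-methoxybenzaldehyde), via vanillylmandelic acid 9 (not isolated), via vanilloylformic acid 10 (not isolated)
Conditions: aq. NaOH, 30 °C; then CuSO4 (cat.), air, aq. NaOH, 95 °C; then aq. HCl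
Reagents that add atoms: none
Why: para-selective hydroxyalkylation of the phenoxide by glyoxylate, Cu-catalysed aerobic oxidation to the aryl glyoxylic acid and decarboxylation on acidification (the technical guaiacol–glyoxylic acid vanillin process).

**Step 5**
Reactants: 11 vanillin, 12 methyl 4-oxobutanoate
Product: 13 methyl (E)-3-formyl-4-(4-hydroxy-3-methoxyphenyl)but-3-enoate
Conditions: pyrrolidine (20 mol%), PhCO2H (20 mol%), toluene, 60 °C, slow addition of 12 (1.5 equiv)
Reagents that add atoms: none
Why: amine-catalysed crossed aldol condensation (Mannich–elimination), in which the enamine of the enolisable aldehyde adds to the vanillin iminium ion and loss of pyrrolidine gives the thermodynamic (E)-2-substituted cinnamaldehyde.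

**Step 6**
Reactants: 13 methyl (E)-3-formyl-4-(4-hydroxy-3-methoxyphenyl)but-3-enoate
Product: 14 (E)-4-[(4-hydroxy-3-methoxyphenyl)methylidene]oxolan-2-ol (lactol, anomeric mixture)
Conditions: DIBAL-H (3.5 equiv), CH2Cl2, −78 °C; Rochelle salt work-up
Reagents that add atoms: none
Why: DIBAL-H 1,2-reduces the enal to the allylic alkoxide and stops the methyl ester at the aluminium hemiacetal at −78 °C, which closes to the five-membered lactol on work-up (partial ester reduction).

**Step 7**
Reactants: 14 (E)-4-[(4-hydroxy-3-methoxyphenyl)methylidene]oxolan-2-ol, 5 syringaldehyde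
Product: 15 (2E,3E)-2-[(4-hydroxy-3,5-dimethoxyphenyl)methylidene]-3-(hydroxymethyl)-4-(4-hydroxy-3-methoxyphenyl)but-3-enal
Conditions: pyrrolidine (30 mol%), EtOH, 4 Å MS, 40 °C
Reagents that add atoms: none
Why: the dienamine of the ring-opened β,γ-unsaturated aldehyde reacts at its α-carbon with the syringaldehyde iminium ion and eliminates pyrrolidine to give the (E)-arylidene enal (amine-catalysed aldol condensation); no stereocenter.

**Step 8**
Reactants: 15 (2E,3E)-2-[(4-hydroxy-3,5-dimethoxyphenyl)methylidene]-3-(hydroxymethyl)-4-(4-hydroxy-3-methoxyphenyl)but-3-enal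
Product: 18 (1S,2R)-7-hydroxy-1-(4-hydroxy-3-methoxyphenyl)-2-(hydroxymethyl)-6,8-dimethoxy-1,2-dihydronaphthalene-3-carbaldehyde, via quinone methide 16 (not isolated), via spirodienone 17 (not isolated)
Conditions: 3,3'-bis(2,4,6-triisopropylphenyl)-BINOL N-triflylphosphoramide (10 mol%, enantiomer chosen for the drawn configuration of 18), 5 Å MS, CH2Cl2 (0.02 M), −40 °C to 23 °C
Reagents that add atoms: none
Why: Proposed new method: the chiral acid protonates the p-hydroxystyrene alkene of 15 at the CH2OH-bearing carbon inside a chiral ion pair (protonating the enal alkene would break its push–pull conjugation), which gives quinone methide 16 and sets that centre as R; the hydrogen-bonded syringyl phenol then attacks the methide carbon through its para (ipso) carbon in a 5-exo closure trans to CH2OH, setting the aryl-bearing centre in spirodienone 17, and the acid-promoted dienone–phenol 1,2-shift of this p-hydroxybenzylic carbon to the neighbouring ring carbon, with retention, expands the five- to the six-membered ring and rearomatises to 18; if protonation is reversible the same catalyst selects in the cyclisation (Curtin–Hammett); the closest known reactions are chiral phosphoric acid catalysis of p-quinone methides made in situ from p-hydroxybenzyl alcohols or hydroxystyrenes, catalytic asymmetric dearomatisation of para-substituted phenols to spiro[4.5]cyclohexadienones followed by stereospecific migration, and the racemic acid cyclisation of dibenzylidenesuccinates.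

**Compound list**
1 | p-cresol (4-methylphenol) | Cc1ccc(O)cc1 | starting material
2 | 2,6-dibromo-4-methylphenol | Cc1cc(Br)c(O)c(Br)c1 | intermediate
3 | 2,6-dibromo-4-(dibromomethyl)phenol | BrC(Br)c1cc(Br)c(O)c(Br)c1 | intermediate
4 | 3,5-dibromo-4-hydroxybenzaldehyde | O=Cc1cc(Br)c(O)c(Br)c1 | intermediate
5 | syringaldehyde (4-hydroxy-3,5-dimethoxybenzaldehyde) | COc1cc(C=O)cc(OC)c1O | intermediate
6 | catechol | Oc1ccccc1O | starting material
7 | guaiacol (2-methoxyphenol) | COc1ccccc1O | intermediate
8 | glyoxylic acid | O=CC(=O)O | starting material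
9 | vanillylmandelic acid (racemic) | COc1cc(C(O)C(=O)O)ccc1O | intermediate
10 | vanilloylformic acid ((4-hydroxy-3-methoxyphenyl)glyoxylic acid) | COc1cc(C(=O)C(=O)O)ccc1O | intermediate
11 | vanillin (4-hydroxy-3-methoxybenzaldehyde) | COc1cc(C=O)ccc1O | intermediate
12 | methyl 4-oxobutanoate | COC(=O)CCC=O | starting material
13 | methyl (E)-3-formyl-4-(4-hydroxy-3-methoxyphenyl)but-3-enoate | COC(=O)C/C(C=O)=C\c1ccc(O)c(OC)c1 | intermediate
14 | (E)-4-[(4-hydroxy-3-methoxyphenyl)methylidene]oxolan-2-ol (hemiacetal centre unassigned) | OC1C/C(=C\c2ccc(O)c(OC)c2)CO1 | intermediate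
15 | (2E,3E)-2-[(4-hydroxy-3,5-dimethoxyphenyl)methylidene]-3-(hydroxymethyl)-4-(4-hydroxy-3-methoxyphenyl)but-3-enal | O=C/C(=C/c1cc(OC)c(O)c(OC)c1)/C(CO)=C\c1ccc(O)c(OC)c1 | intermediate
16 | (2E,3R)-2-[(4-hydroxy-3,5-dimethoxyphenyl)methylidene]-3-(hydroxymethyl)-4-(3-methoxy-4-oxocyclohexa-2,5-dien-1-ylidene)butanal (p-quinone methide, exocyclic methide geometry unassigned) | O=C/C(=C/c1cc(OC)c(O)c(OC)c1)[C@H](CO)C=C1C=CC(=O)C(OC)=C1 | intermediate
17 | (3R,4S)-4-(4-hydroxy-3-methoxyphenyl)-3-(hydroxymethyl)-7,9-dimethoxy-8-oxospiro[4.5]deca-1,6,9-triene-2-carbaldehyde | O=C1C(OC)=CC2(C=C1OC)C=C(C=O)[C@H](CO)[C@H]2c1ccc(O)c(OC)c1 | intermediate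
18 | (1S,2R)-7-hydroxy-1-(4-hydroxy-3-methoxyphenyl)-2-(hydroxymethyl)-6,8-dimethoxy-1,2-dihydronaphthalene-3-carbaldehyde | COc1cc([C@H]2c3c(cc(OC)c(O)c3OC)C=C(C=O)[C@@H]2CO)ccc1O | target

**Step count and risks**
Total steps: 8. Longest linear sequence: 6 (6 → 7 → 11 → 13 → 14 → 15 → 18).

Most likely to fail:

Step 8 (the proposed new step). The risks are low enantioselectivity, a racemic background cyclisation, and diversion of the γ-hydroxy enal through its lactol to furan-type products. The fallback sets out from 15 and comes back at 18 with known chemistry: 15 is cyclised with an achiral acid (TFA, CH2Cl2, 0 °C, the established acid cyclisation of (E,E)-dibenzylidenesuccinate-type dienes to trans-1-aryl-1,2-dihydronaphthalenes). This gives the racemic trans product, that is 18 together with its enantiomer (1R,2S)-7-hydroxy-1-(4-hydroxy-3-methoxyphenyl)-2-(hydroxymethyl)-6,8-dimethoxy-1,2-dihydronaphthalene-3-carbaldehyde F1. Preparative chiral SFC on an amylose carbamate phase removes F1 and delivers 18; the yield is capped at 50%.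

Step 7. Lactol 14 can aromatise to a 3-benzylfuran, the dienamine can react at its γ-carbon, and 15 can start to cyclise racemically under the amine. The fallback sets out from 13 and comes back at 15, putting the second arylidene on at the lactone oxidation level instead. Luche reduction of 13 (NaBH4, CeCl3·7H2O, MeOH, 0 °C, then 1 M HCl) gives directly (E)-4-[(4-hydroxy-3-methoxyphenyl)methylidene]oxolan-2-one F2. Stobbe-type condensation of F2 with 5 (NaOMe, MeOH, 65 °C) gives (3E,4E)-3-[(4-hydroxy-3,5-dimethoxyphenyl)methylidene]-4-[(4-hydroxy-3-methoxyphenyl)methylidene]oxolan-2-one F3. DIBAL-H (CH2Cl2, −78 °C) reduces F3 to its lactol, which is the ring-closed tautomer of 15.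

Step 5. Vanillin is a weak electrophile, 12 can self-condense, and the alkene of 13 can drift into conjugation with the ester. The fallback sets out from 11 and comes back at 14, replacing the aldol condensation by a Wittig olefination and skipping 13. Maleic anhydride (O=C1OC(=O)C=C1, 7 heavy atoms) and PPh3 (acetone, 23 °C) give 3-(triphenyl-λ5-phosphanylidene)oxolane-2,5-dione F4. Wittig reaction of F4 with 11 (toluene, 80 °C) gives (E)-3-[(4-hydroxy-3-methoxyphenyl)methylidene]oxolane-2,5-dione F5. Methanol (60 °C) opens the anhydride at the non-conjugated carbonyl to (E)-2-[(4-hydroxy-3-methoxyphenyl)methylidene]-4-methoxy-4-oxobutanoic acid F6. BH3·SMe2 (THF, 0 °C, neutral work-up) reduces only the acid to methyl (E)-3-(hydroxymethyl)-4-(4-hydroxy-3-methoxyphenyl)but-3-enoate F7. DIBAL-H (CH2Cl2, −78 °C) takes F7 to 14.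

**Further compounds**
F1 | step 8 | (1R,2S)-7-hydroxy-1-(4-hydroxy-3-methoxyphenyl)-2-(hydroxymethyl)-6,8-dimethoxy-1,2-dihydronaphthalene-3-carbaldehyde | COc1cc([C@@H]2c3c(cc(OC)c(O)c3OC)C=C(C=O)[C@H]2CO)ccc1O
F2 | step 7 | (E)-4-[(4-hydroxy-3-methoxyphenyl)methylidene]oxolan-2-one | O=C1C/C(=C\c2ccc(O)c(OC)c2)CO1
F3 | step 7 | (3E,4E)-3-[(4-hydroxy-3,5-dimethoxyphenyl)methylidene]-4-[(4-hydroxy-3-methoxyphenyl)methylidene]oxolan-2-one | O=C1OC/C(=C/c2ccc(O)c(OC)c2)/C1=C\c1cc(OC)c(O)c(OC)c1
F4 | step 5 | 3-(triphenyl-λ5-phosphanylidene)oxolane-2,5-dione | O=C1CC(=P(c2ccccc2)(c2ccccc2)c2ccccc2)C(=O)O1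
F5 | step 5 | (E)-3-[(4-hydroxy-3-methoxyphenyl)methylidene]oxolane-2,5-dione | O=C1C/C(=C\c2ccc(O)c(OC)c2)C(=O)O1
F6 | step 5 | (E)-2-[(4-hydroxy-3-methoxyphenyl)methylidene]-4-methoxy-4-oxobutanoic acid | COC(=O)C/C(C(=O)O)=C\c1ccc(O)c(OC)c1
F7 | step 5 | methyl (E)-3-(hydroxymethyl)-4-(4-hydroxy-3-methoxyphenyl)but-3-enoate | COC(=O)C/C(CO)=C\c1ccc(O)c(OC)c1
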